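3.24 is the number to start from: at 10.0 min the cedar run held that many times as much target as catalyst charged, both taken as fractions of the starting material charged.

| setting | ash | cedar | maple | Thursday's | Wednesday's |
|---|---|---|---|---|---|
| starting material | 1.2 M | 1.2 M | 0.60 M | 1.2 M | 1.2 M |
| partner | 0.70 equiv | 0.70 equiv | 0.70 equiv | 0.700 equiv | 0.700 equiv |
| free catalyst | 4.5 mol% | 6.8 mol% | 9 mol% | 9 mol% | 9 mol% |
| temperature | 65 °C | 78 °C | 65 °C | 70 °C | 85 °C |
| remark | run made earlier | run made earlier | run made earlier |  |  |
| time |  |  |  | 10 min | 10 min |

| ash: time / min | ash: target / % | cedar: time / min | cedar: target / % | maple: time / min | maple: target / % |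
|---|---|---|---|---|---|
| 1.00 | 1 | 2.50 | 10 | 1.00 | 0 |
| 3.00 | 9 | 5.00 | 14 | 3.00 | 5 |
| 6.00 | 10 | 8.00 | 21 | 6.00 | 7 |
| 8.00 | 12 | 10.0 | 22 | 8.00 | 11 |
| 12.0 | 20 | 12.0 | 24 | 12.0 | 15 |

(scatter of a reading: 1.5 percentage points)

- which of the two there is more of at the end, Thursday's (target / isomer of the product)
- which of the two there is more of at the end, Wednesday's (target / isomer of the product)
- target at the end, in percent of the starting material charged, Thursday's
- target at the end, in percent of the starting material charged, Wednesday's



You might simply multiply: Thursday's loading of 9 mol% times that count gives 29.2 % target. First objection: does the count travel between flasks? Not from maple to ash: at 12.0 min maple stands at 1.67 and ash, at the same temperature, at 4.44, which is more, but these two differ in starting concentration and in loading together, so the gap can't be laid to either one. So set maple aside and keep ash and cedar, which share Thursday's starting concentration.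

Second objection: temperature. Taking the midpoint of its readings at 8.00 min and 12.0 min, ash at 65 °C gives 3.56. Cedar, hotter and with a higher loading, gives less. Thursday's 70 °C lies between them, and this pair shows no gain of count with heat, though its loadings differ too.

Third objection: from ash to cedar the count falls while the loading rises, so plain multiplying may overshoot. Carry that fall on to 9 mol%, laying it wholly to loading, and you get 2.93. This is my turnover count, target per catalyst charged at the asked time, and it gives 26.4 % target for Thursday's. But the fall is worth 2.2 percentage points of target at cedar's loading against a scatter of 1.5 points per reading, so it is a lean, not a measurement. Wednesday's 85 °C lies beyond cedar's temperature; I allow it no gain from heat and keep 26.4 %. The readings report target and say nothing of isomer, so I name target in both flasks, on weak ground.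

The forecast gave 26 % (18 % to 35 %) with target ahead on Thursday's, and 24 % (14 % to 35 %), below my figure, with isomer of the product ahead on Wednesday's: “If the loss is isomerisation, which the data cannot show directly, isomer probably leads there.” Thursday's ends with 25.3 % target and 4.20 % isomer, Wednesday's with 23.0 % and 3.86 %, so their counts are 2.81 and 2.56.

    target ⇌ isomer of the product (K = 0.230, k = 0.0560 min⁻¹, Ea = 96.0 kJ mol⁻¹, ΔH = −20.0 kJ mol⁻¹)
    catalyst intermediate D ⇌ free catalyst + target (K = 0.880 M, k = 300 min⁻¹, Ea = 80.0 kJ mol⁻¹, ΔH = −40.0 kJ mol⁻¹)
    catalyst intermediate B ⇌ by-product + catalyst intermediate C (K = 3.60 M, k = 270 min⁻¹, Ea = 89.0 kJ mol⁻¹, ΔH = −29.0 kJ mol⁻¹)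
    starting material + free catalyst ⇌ catalyst intermediate A (K = 0.280 L mol⁻¹, k = 0.870 L mol⁻¹ min⁻¹, Ea = 53.0 kJ mol⁻¹, ΔH = −65.0 kJ mol⁻¹)
    partner + catalyst intermediate A → catalyst intermediate B (k = 8.50 L mol⁻¹ min⁻¹, Ea = 71.0 kJ mol⁻¹)
    catalyst intermediate C → catalyst intermediate D (k = 330 min⁻¹, Ea = 87.0 kJ mol⁻¹)
    2 catalyst intermediate D → spent catalyst (k = 4.90 L mol⁻¹ min⁻¹, Ea = 68.0 kJ mol⁻¹)
    (constants at 70 °C)

Part of what holds the count down shows in Wednesday's: without the falling back of free catalyst and target to catalyst intermediate D, that flask ends at 43.9 % target instead of 23.0 %, a count of 4.88. Now read Thursday's flask at 4.0 min. Between its readings, cedar has 56.4 % of its 10.0 min target by then, so the count becomes 1.65, or 14.9 % target; the flask gives 14.9 %.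

The earlier runs and the new flask were computed for an exercise; the scatter is artificial.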